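Ring C of the flavanone is a β-aryloxy ketone in which O1 and the C4 acyl carbon sit ortho on ring A and C2 is benzylic to ring B. Everything rests on cutting C3–C4 and O1–C2 together, which reveals 2-hydroxy-4,6-dimethoxybenzaldehyde (O1–C8a–C4a–C4) and 3,4,5-trimethoxystyrene (C2=C3). The key step is a copper/bis(oxazoline)-catalysed oxidative radical [4+2] annulation: the aroyl radical of the aldehyde adds to the styrene terminus (C3–C4), and the benzylic radical is captured at the chiral copper-bound phenoxide (O1–C2), closing ring C and setting C2 as S in one operation. The precursor is thus just an aldehyde and an alkene, neither containing the pyranone ring.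

Key step: step 2

Assumption: the sense of induction of the copper/bis(oxazoline) step cannot be assigned in advance; the (S,S)-ligand is written, and its equally available (R,R)-antipode is used instead if it proves to favour the 2R product.

Step 1
Reactants: 1 3,4,5-trimethoxybenzaldehyde
Product: 2 5-ethenyl-1,2,3-trimethoxybenzene (3,4,5-trimethoxystyrene)
Conditions: Ph3PCH3Br, KOtBu, THF, 0 °C to rt
Reagents that add atoms: methyltriphenylphosphonium bromide, C[P+](c1ccccc1)(c1ccccc1)c1ccccc1.[Br-]
Why: Wittig methylenation of a non-enolisable aryl aldehyde with the unstabilised methylide should be clean; the aryl methyl ethers are inert to KOtBu and a terminal alkene raises no stereochemical issue.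

Step 2
Reactants: 2 5-ethenyl-1,2,3-trimethoxybenzene; 3 2-hydroxy-4,6-dimethoxybenzaldehyde
Product: 5 (2S)-5,7-dimethoxy-2-(3,4,5-trimethoxyphenyl)-2,3-dihydro-4H-chromen-4-one, via benzylic radical adduct 4 (not isolated)
Conditions: Cu(MeCN)4PF6 (10 mol %), (S,S)-tBu-BOX [2,2'-(propane-2,2-diyl)bis((4S)-4-tert-butyl-4,5-dihydrooxazole)] (12 mol %), tBuOOBz (1.5 equiv), 2 (2 equiv), PhCF3, 25 °C, under argon
Reagents that add atoms: none
Why: Proposed new method: monovalent copper cleaves the perester into a tert-butoxyl radical and a divalent copper benzoate that exchanges for the phenoxide of 3; tert-butoxyl abstracts the formyl hydrogen, the nucleophilic aroyl radical adds to the unsubstituted terminus of 2 (bond C3–C4) to give benzylic radical 4, and 4 recombines with the bis(oxazoline)-bound divalent copper that already carries O1, so that reductive elimination from trivalent copper forms O1–C2 and returns monovalent copper. The closest known reaction types are the copper/peroxide oxidative coupling of aldehyde-derived acyl radicals with styrenes and the copper/bis(oxazoline) radical relay that turns a benzylic radical into a C–O bond with control of configuration (enantioselective oxy-functionalising lactonisation of aryl alkenoic acids, Kharasch–Sosnovsky oxidation); their merger into a two-component annulation with a phenol as the oxygen partner has not been shown. Ring C is closed as a six-membered ring by C(sp3)–O reductive elimination from a seven-membered cuprocycle containing O1 and C2, which corresponds to a 6-exo-tet displacement at C2 if the phenoxide attacks from outside the coordination sphere. C2 is the only new stereocentre and its configuration is controlled by the twofold-symmetric bis(oxazoline) ligand on copper, which differentiates the two faces of the planar benzylic radical at the capture and reductive-elimination stage. The step needs formyl C–H abstraction in preference to phenol O–H abstraction (the phenol is internally hydrogen-bonded or copper-bound and carries no ortho or para donor), addition at the terminal alkene carbon (benzylic stabilisation of 4), and inner-sphere capture faster than outer-sphere oxidation and proton loss to the chalcone, which the 2-acylphenoxide chelate secures by holding the chiral copper centre next to the radical.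

Compound list
1 | 3,4,5-trimethoxybenzaldehyde | COc1cc(C=O)cc(OC)c1OC | starting material
2 | 5-ethenyl-1,2,3-trimethoxybenzene (3,4,5-trimethoxystyrene) | C=Cc1cc(OC)c(OC)c(OC)c1 | intermediate
3 | 2-hydroxy-4,6-dimethoxybenzaldehyde | COc1cc(O)c(C=O)c(OC)c1 | starting material
4 | benzylic radical adduct, 3-(2-hydroxy-4,6-dimethoxyphenyl)-3-oxo-1-(3,4,5-trimethoxyphenyl)propyl radical (not isolated) | COc1cc(O)c(C(=O)C[CH]c2cc(OC)c(OC)c(OC)c2)c(OC)c1 | intermediate
5 | (2S)-5,7-dimethoxy-2-(3,4,5-trimethoxyphenyl)-2,3-dihydro-4H-chromen-4-one | COc1cc(OC)c2c(c1)O[C@H](c1cc(OC)c(OC)c(OC)c1)CC2=O | target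

Total step count: 2
Longest linear sequence: 2 steps (1 → 2 → 5)

Steps most likely to fail (the route has two steps, so both are ranked):

1. Step 2 (Proposed new method). What may go wrong: the benzylic radical may be oxidised outside the ligand sphere and cyclise without facial control, or lose a proton to the open-chain chalcone. The product may also be dehydrogenated further across C2–C3. Either way enantiopurity or chemoselectivity would be lost. The fallback uses known chemistry, sets out from 3 and comes back at 5. Commercial 3,4,5-trimethoxybenzoyl chloride is acylated onto dimethylsulfoxonium methylide (Me3S(O)I, KOtBu, THF, reflux) to give the sulfoxonium ylide dimethylsulfoxonium 2-oxo-2-(3,4,5-trimethoxyphenyl)ethylide F1. Aldehydic C–H activation of 3 with trivalent rhodium ([Cp*RhCl2]2, AgSbF6, NaOAc, DCE, 100 °C) and carbene insertion of F1 should give the 1,3-diketone 1-(2-hydroxy-4,6-dimethoxyphenyl)-3-(3,4,5-trimethoxyphenyl)propane-1,3-dione F2. F2 cyclodehydrates in the same flask to the flavone 5,7-dimethoxy-2-(3,4,5-trimethoxyphenyl)-4H-chromen-4-one F3, so C3–C4 and O1–C2 are again made in one operation. Asymmetric hydrogenation of the C2=C3 bond with a chiral ruthenium N-heterocyclic carbene catalyst (Ru(cod)(2-methylallyl)2, chiral SINpEt·HBF4, KOtBu, H2, toluene, rt), with the ligand antipode chosen for 2S, should give 5 together with the over-reduced cis-flavan-4-ol (2S,4S)-5,7-dimethoxy-2-(3,4,5-trimethoxyphenyl)chroman-4-ol F4. Periodinane oxidation of the crude mixture (DMP, CH2Cl2, rt) should converge F4 on 5.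

2. Step 1. What may go wrong: incomplete methylenation, or loss of the electron-rich styrene by polymerisation while the phosphine oxide is being removed. The fallback is a Peterson olefination that sets out from 1 and comes back at 2. Addition of Me3SiCH2MgCl (THF, 0 °C) should give the β-hydroxysilane 1-(3,4,5-trimethoxyphenyl)-2-(trimethylsilyl)ethanol F5. Syn-elimination with KH (THF, rt) should then give 2 with a volatile silicon by-product in place of the phosphine oxide.

Further compounds
F1 | step 2 | dimethylsulfoxonium 2-oxo-2-(3,4,5-trimethoxyphenyl)ethylide | COc1cc(C(=O)C=S(C)(C)=O)cc(OC)c1OC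
F2 | step 2 | 1-(2-hydroxy-4,6-dimethoxyphenyl)-3-(3,4,5-trimethoxyphenyl)propane-1,3-dione | COc1cc(O)c(C(=O)CC(=O)c2cc(OC)c(OC)c(OC)c2)c(OC)c1
F3 | step 2 | 5,7-dimethoxy-2-(3,4,5-trimethoxyphenyl)-4H-chromen-4-one | COc1cc(OC)c2c(c1)oc(-c1cc(OC)c(OC)c(OC)c1)cc2=O
F4 | step 2 | (2S,4S)-5,7-dimethoxy-2-(3,4,5-trimethoxyphenyl)chroman-4-ol | COc1cc(OC)c2c(c1)O[C@H](c1cc(OC)c(OC)c(OC)c1)C[C@@H]2O
F5 | step 1 | 1-(3,4,5-trimethoxyphenyl)-2-(trimethylsilyl)ethanol (racemic) | COc1cc(C(O)C[Si](C)(C)C)cc(OC)c1OC
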